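**Strategy.** In prostanoid numbering (C1 carboxyl carbon, ring C8–C12, C9 carbonyl, C15 acetoxy carbon), the cyclopentenone is disconnected at C11–C12. Its C9 ketone lies between the C10=C11 alkene and the C8–C12 bond, so unsaturation at C8=C12 reveals a divinyl ketone; this is the feature exploited. A silicon-directed Nazarov cyclisation of an acyclic β-silyl trienone forms C11–C12 and so closes the ring, leaves the alkene at C10=C11 by loss of Me3Si from C11, and sets C12 (chiral acid) and C8 (ketonisation to trans) in one operation. The precursor carries Me3Si on C11, E alkenes at C8=C12 and C13=C14, the 15S acetate and a C1 methyl ester.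

Key step: step 6

Remark (catalyst sense): TRIP, 3,3'-bis(2,4,6-triisopropylphenyl)-1,1'-binaphthyl-2,2'-diyl hydrogen phosphate, is used as whichever antipode gives 12S, and C15 is too remote to cause a mismatch.

Remark (C8): proton delivery to the ring dienol from the face away from the C12 substituent would place the C8 chain cis to it, so the trans relationship is planned as the thermodynamic result of reversible enolisation at C8, not as a kinetic one.

**Step 1**
Reactants: 1 (S)-oct-1-en-3-ol
Product: 2 (S)-oct-1-en-3-yl acetate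
Conditions: Ac2O, pyridine, DMAP (cat.), CH2Cl2, 0 °C to rt
Reagents that add atoms: acetic anhydride, CC(=O)OC(C)=O
Why: DMAP-catalysed O-acylation of a secondary allylic alcohol, in which the C–O bond at the stereocentre is untouched, so the S configuration (the future C15) is carried over unchanged.

**Step 2**
Reactants: 2 (S)-oct-1-en-3-yl acetate; 3 crotonaldehyde
Product: 4 (2E,4S)-4-(acetyloxy)non-2-enal
Conditions: 3 (excess), second-generation Hoveyda–Grubbs catalyst (cat.), CH2Cl2, 40 °C
Reagents that add atoms: none
Why: Olefin cross-metathesis of a terminal allylic acetate with an electron-poor enal partner used in excess, in which the ruthenium carbene tolerates aldehyde and ester, propene is lost, the conjugated E enal is the favoured product and the allylic stereocentre takes no part.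

**Step 3**
Reactants: 5 methyl 9-chloro-9-oxononanoate; 6 (E)-1,2-bis(trimethylsilyl)ethene
Product: 7 methyl (10E)-9-oxo-11-(trimethylsilyl)undec-10-enoate
Conditions: AlCl3, CH2Cl2, –20 to 0 °C
Reagents that add atoms: none
Why: Friedel–Crafts-type acylative ipso-desilylation of a vinylsilane, in which the acylium ion attacks the silicon-bearing carbon, the β-silyl cation loses Me3SiCl with retention of the E geometry, the deactivated β-silyl enone is not acylated again and the methyl ester only coordinates AlCl3.

**Step 4**
Reactants: 7 methyl (10E)-9-oxo-11-(trimethylsilyl)undec-10-enoate; 4 (2E,4S)-4-(acetyloxy)non-2-enal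
Product: 10 methyl (10E)-8-[(2E,4S)-4-(acetyloxy)-1-hydroxynon-2-en-1-yl]-9-oxo-11-(trimethylsilyl)undec-10-enoate (mixture of C8/C12 diastereomers), via dibutylboron enolate 8 (not isolated), via boron aldolate 9 (not isolated)
Conditions: Bu2BOTf, i-Pr2NEt, CH2Cl2, –78 °C; then 4, –78 to 0 °C; pH 7 buffer, MeOH, 30% H2O2, 0 °C
Reagents that add atoms: none
Why: Boron-mediated aldol addition, in which soft enolisation can occur only at C8 (the other α-carbon is vinylic and the C1 ester is not enolised), the enolate adds 1,2 to the enal through a closed six-membered transition state without touching the acetate, and the C8/C12 configurations are irrelevant because both carbons become sp2 in step 5.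

**Step 5**
Reactants: 10 methyl (10E)-8-[(2E,4S)-4-(acetyloxy)-1-hydroxynon-2-en-1-yl]-9-oxo-11-(trimethylsilyl)undec-10-enoate
Product: 12 methyl (8E,10E)-8-[(2E,4S)-4-(acetyloxy)non-2-en-1-ylidene]-9-oxo-11-(trimethylsilyl)undec-10-enoate, via allylic mesylate 11 (not isolated)
Conditions: MsCl, Et3N, CH2Cl2, –20 °C; then DBU, 0 °C to rt
Reagents that add atoms: none
Why: Sulfonylation followed by E1cB β-elimination through the C8 enolate, which should give the thermodynamically preferred E alkene at C8=C12 (C13 trans to the C9 carbonyl) and leaves C15 untouched.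

**Step 6**
Reactants: 12 methyl (8E,10E)-8-[(2E,4S)-4-(acetyloxy)non-2-en-1-ylidene]-9-oxo-11-(trimethylsilyl)undec-10-enoate
Product: 14 methyl 7-[(1R,2S)-2-[(1E,3S)-3-(acetyloxy)oct-1-en-1-yl]-5-oxocyclopent-3-en-1-yl]heptanoate, via ring dienol 13 (not isolated)
Conditions: Zn(OTf)2 (5 mol%), TRIP (6 mol%; the antipode that gives 12S), PhOH (1.1 equiv), ClCH2CH2Cl, 40 °C
Reagents that add atoms: none
Why: Zn(OTf)2 activates the C9 carbonyl and the hydroxypentadienyl cation (C11–C10–C9–C8–C12) closes the five-membered ring by thermally allowed 4π conrotatory electrocyclisation, forming C11–C12; the closest known reaction is the silicon-directed Nazarov cyclisation of β-silyl divinyl ketones in its cooperative Lewis acid/chiral Brønsted acid form. The β-silicon effect holds the oxyallyl charge at C10, so Me3Si leaves from C11 (taken up by phenol) and the alkene is placed at C10=C11 and not at the more substituted C8=C12 position, which keeps C8 and C12 stereogenic. C12 is set by torquoselectivity: the chiral phosphate bound at the activated carbonyl selects one helical sense of the cation and so one direction of conrotation, and the single E geometry at C8=C12 turns that sense into one configuration (12S). C8 is set when dienol 13 ketonises: C8–H stays exchangeable through the enol under the acidic conditions, so the more stable trans arrangement (8R) should be reached even if kinetic protonation first gives the cis epimer. The step needs regiocontrol of the alkene (secured by silicon on C11) and closure at C12 in preference to reaction at the vinylogous C14 terminus, which is helped by the C8 substituent enforcing the reactive s-trans/s-trans conformer and by the electron-withdrawing 15-acetate disfavouring ionisation at C15; the reaction is stopped at full conversion so the alkene does not drift into conjugation with C13=C14.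

**Step 7**
Reactants: 14 methyl 7-[(1R,2S)-2-[(1E,3S)-3-(acetyloxy)oct-1-en-1-yl]-5-oxocyclopent-3-en-1-yl]heptanoate
Product: 15 7-[(1R,2S)-2-[(1E,3S)-3-(acetyloxy)oct-1-en-1-yl]-5-oxocyclopent-3-en-1-yl]heptanoic acid
Conditions: Candida antarctica lipase B (immobilised), pH 7.0 phosphate buffer/acetone, 30 °C
Reagents that add atoms: water, O
Why: Lipase-catalysed ester hydrolysis through an acyl-enzyme at neutral pH, in which the unhindered methyl ester at the end of the flexible C1–C7 chain is a typical substrate, the C15 acetate (a secondary ester flanked by two large groups) should react far more slowly, and the absence of base avoids alkene migration and epimerisation at C8 and C12.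

**Compound list**
1 | (S)-oct-1-en-3-ol | CCCCC[C@@H](C=C)O | starting material
2 | (S)-oct-1-en-3-yl acetate | CCCCC[C@@H](C=C)OC(C)=O | intermediate
3 | crotonaldehyde | C/C=C/C=O | starting material
4 | (2E,4S)-4-(acetyloxy)non-2-enal | CCCCC[C@@H](/C=C/C=O)OC(C)=O | intermediate
5 | methyl 9-chloro-9-oxononanoate | COC(=O)CCCCCCCC(=O)Cl | starting material
6 | (E)-1,2-bis(trimethylsilyl)ethene | C[Si](C)(C)/C=C/[Si](C)(C)C | starting material
7 | methyl (10E)-9-oxo-11-(trimethylsilyl)undec-10-enoate | COC(=O)CCCCCCCC(=O)/C=C/[Si](C)(C)C | intermediate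
8 | methyl (8Z,10E)-9-[(dibutylboranyl)oxy]-11-(trimethylsilyl)undeca-8,10-dienoate (dibutylboron enolate) | COC(=O)CCCCCC/C=C(\OB(CCCC)CCCC)/C=C/[Si](C)(C)C | intermediate (not isolated)
9 | dibutylboron aldolate of 10 (C8/C12 configuration undefined) | CCCCC[C@@H](/C=C/C(OB(CCCC)CCCC)C(CCCCCCC(=O)OC)C(=O)/C=C/[Si](C)(C)C)OC(C)=O | intermediate (not isolated)
10 | methyl (10E)-8-[(2E,4S)-4-(acetyloxy)-1-hydroxynon-2-en-1-yl]-9-oxo-11-(trimethylsilyl)undec-10-enoate (C8/C12 diastereomer mixture) | CCCCC[C@@H](/C=C/C(O)C(CCCCCCC(=O)OC)C(=O)/C=C/[Si](C)(C)C)OC(C)=O | intermediate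
11 | C12 methanesulfonate of 10 (allylic mesylate) | CCCCC[C@@H](/C=C/C(OS(C)(=O)=O)C(CCCCCCC(=O)OC)C(=O)/C=C/[Si](C)(C)C)OC(C)=O | intermediate (not isolated)
12 | methyl (8E,10E)-8-[(2E,4S)-4-(acetyloxy)non-2-en-1-ylidene]-9-oxo-11-(trimethylsilyl)undec-10-enoate (β-silyl trienone) | C[Si](C)(C)/C=C/C(=O)/C(CCCCCCC(=O)OC)=C/C=C/[C@H](CCCCC)OC(C)=O | intermediate
13 | methyl 7-[(5S)-5-[(1E,3S)-3-(acetyloxy)oct-1-en-1-yl]-2-hydroxycyclopenta-1,3-dien-1-yl]heptanoate (ring dienol) | CCCCC[C@@H](/C=C/[C@H]1C=CC(O)=C1CCCCCCC(=O)OC)OC(C)=O | intermediate (not isolated)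
14 | methyl 7-[(1R,2S)-2-[(1E,3S)-3-(acetyloxy)oct-1-en-1-yl]-5-oxocyclopent-3-en-1-yl]heptanoate | CCCCC[C@@H](/C=C/[C@H]1C=CC(=O)[C@@H]1CCCCCCC(=O)OC)OC(C)=O | intermediate
15 | 7-[(1R,2S)-2-[(1E,3S)-3-(acetyloxy)oct-1-en-1-yl]-5-oxocyclopent-3-en-1-yl]heptanoic acid | CCCCC[C@@H](/C=C/[C@H]1C=CC(=O)[C@@H]1CCCCCCC(=O)O)OC(C)=O | target

**Step count.** Total: 7 steps. Longest linear sequence: 6 steps (1 → 2 → 4 → 10 → 12 → 14 → 15); ketone 7 is made in one step on the convergent branch.

**Steps most likely to fail**

Step 6. The extended cation may react at its vinylogous C14 terminus (capture by phenol, oligomerisation) instead of closing C11–C12. Torquoselectivity may be insufficient with a flexible acyclic substrate. The ring alkene may migrate on to C8=C12 under the acid and erase both stereocentres. The fallback builds the ring-substituent pattern by conjugate addition and forms the ring alkene by β-elimination. It sets out from 2 and returns at 14. The purchased enone methyl 7-[(3R)-3-[(tert-butyldimethylsilyl)oxy]-5-oxocyclopent-1-en-1-yl]heptanoate F1 takes up a vinyl cuprate (CH2=CHMgBr, CuBr·SMe2 cat., THF, –78 °C) anti to the silyloxy group. Protonation of the enolate should give the all-trans ketone methyl 7-[(1R,2R,3R)-3-[(tert-butyldimethylsilyl)oxy]-2-ethenyl-5-oxocyclopentyl]heptanoate F2. Cross-metathesis of F2 with an excess of 2 (second-generation Hoveyda–Grubbs catalyst, CH2Cl2, 40 °C) should give methyl 7-[(1R,2R,3R)-2-[(1E,3S)-3-(acetyloxy)oct-1-en-1-yl]-3-[(tert-butyldimethylsilyl)oxy]-5-oxocyclopentyl]heptanoate F3. Desilylation (HF·pyridine, MeCN, 0 °C) gives methyl 7-[(1R,2R,3R)-2-[(1E,3S)-3-(acetyloxy)oct-1-en-1-yl]-3-hydroxy-5-oxocyclopentyl]heptanoate F4. Acid-mediated dehydration of this β-hydroxy ketone (AcOH/H2O, 60 °C) should give 14.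

Step 7. The lipase may also cleave the C15 acetate, or hydrolysis of the poorly water-soluble ester may stall. The fallback gives up selectivity and restores the acetate afterwards. It sets out from 14 and returns at 15. Exhaustive enzymatic hydrolysis of both esters (porcine liver esterase, pH 7.5 buffer, extended time) gives 7-[(1R,2S)-2-[(1E,3S)-3-hydroxyoct-1-en-1-yl]-5-oxocyclopent-3-en-1-yl]heptanoic acid F5. Ac2O/pyridine then acetylates the C15 hydroxyl, and any mixed anhydride formed at the carboxyl group is hydrolysed on aqueous work-up to give 15.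

Step 5. Substitution or ionisation at the doubly activated C12 sulfonate may compete with elimination, E selectivity at C8=C12 may be incomplete, and the amine base may degrade the cross-conjugated trienone. The fallback forms C8=C12 by Wittig olefination. It sets out from 7 and returns at 12. The dibutylboron enolate 8 is brominated with NBS (CH2Cl2, –78 °C) to methyl (10E)-8-bromo-9-oxo-11-(trimethylsilyl)undec-10-enoate F6. PPh3 (toluene, 60 °C) gives [(10E)-1-methoxy-1,9-dioxo-11-(trimethylsilyl)undec-10-en-8-yl]triphenylphosphonium bromide F7. Aqueous Na2CO3/CH2Cl2 gives the acyl-stabilised ylide methyl (10E)-9-oxo-8-(triphenyl-λ5-phosphanylidene)-11-(trimethylsilyl)undec-10-enoate F8. Olefination of F8 with aldehyde 4 (toluene, 90 °C) should give 12 with the E geometry typical of stabilised α-substituted ylides, without a hydroxy ketone, a sulfonate or an amine base.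

**Further compounds**
F1 | step 6 | methyl 7-[(3R)-3-[(tert-butyldimethylsilyl)oxy]-5-oxocyclopent-1-en-1-yl]heptanoate | COC(=O)CCCCCCC1=C[C@H](O[Si](C)(C)C(C)(C)C)CC1=O
F2 | step 6 | methyl 7-[(1R,2R,3R)-3-[(tert-butyldimethylsilyl)oxy]-2-ethenyl-5-oxocyclopentyl]heptanoate | C=C[C@H]1[C@H](O[Si](C)(C)C(C)(C)C)CC(=O)[C@@H]1CCCCCCC(=O)OC
F3 | step 6 | methyl 7-[(1R,2R,3R)-2-[(1E,3S)-3-(acetyloxy)oct-1-en-1-yl]-3-[(tert-butyldimethylsilyl)oxy]-5-oxocyclopentyl]heptanoate | CCCCC[C@@H](/C=C/[C@H]1[C@H](O[Si](C)(C)C(C)(C)C)CC(=O)[C@@H]1CCCCCCC(=O)OC)OC(C)=O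
F4 | step 6 | methyl 7-[(1R,2R,3R)-2-[(1E,3S)-3-(acetyloxy)oct-1-en-1-yl]-3-hydroxy-5-oxocyclopentyl]heptanoate | CCCCC[C@@H](/C=C/[C@H]1[C@H](O)CC(=O)[C@@H]1CCCCCCC(=O)OC)OC(C)=O
F5 | step 7 | 7-[(1R,2S)-2-[(1E,3S)-3-hydroxyoct-1-en-1-yl]-5-oxocyclopent-3-en-1-yl]heptanoic acid | CCCCC[C@@H](/C=C/[C@H]1C=CC(=O)[C@@H]1CCCCCCC(=O)O)O
F6 | step 5 | methyl (10E)-8-bromo-9-oxo-11-(trimethylsilyl)undec-10-enoate | COC(=O)CCCCCCC(Br)C(=O)/C=C/[Si](C)(C)C
F7 | step 5 | [(10E)-1-methoxy-1,9-dioxo-11-(trimethylsilyl)undec-10-en-8-yl]triphenylphosphonium bromide | COC(=O)CCCCCCC(C(=O)/C=C/[Si](C)(C)C)[P+](c1ccccc1)(c1ccccc1)c1ccccc1.[Br-]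
F8 | step 5 | methyl (10E)-9-oxo-8-(triphenyl-λ5-phosphanylidene)-11-(trimethylsilyl)undec-10-enoate | COC(=O)CCCCCCC(C(=O)/C=C/[Si](C)(C)C)=P(c1ccccc1)(c1ccccc1)c1ccccc1
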